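(The data were computed on assumed constants; noise was put on by code.)

The product was what I followed in these flasks, and the question was how much of the starting material lost had become product.

in all of them: starting material 0.20 M
- maple: coupling partner 0.16 M; capture agent 4 mM; run made earlier
- larch: coupling partner 0.36 M; capture agent 4 mM; run made earlier
- cedar: coupling partner 0.24 M; capture agent 2 mM; run made earlier
- dawn: coupling partner 0.240 M; capture agent 4.00 mM; time 25 min
- autumn: coupling partner 0.240 M; capture agent 4.00 mM; time 30 min

| run | time / min | intermediate B / % | intermediate D / % | product / % | intermediate E / % | starting material / % |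
|---|---|---|---|---|---|---|
| maple | 4.00 | 9.1 | 1.2 | 19.7 | 0 | 68.9 |
| maple | 10.0 | 10.2 | 5.3 | 30.7 | 1.9 | 50.6 |
| maple | 20.0 | 7.5 | 9.9 | 36.9 | 3.0 | 40.8 |
| maple | 30.0 | 6.2 | 11.8 | 38.0 | 4.3 | 37.0 |
| larch | 4.00 | 16.1 | 2.6 | 35.1 | 1.8 | 42.2 |
| larch | 10.0 | 15.4 | 10.6 | 51.7 | 4.0 | 17.6 |
| larch | 20.0 | 8.2 | 20.1 | 58.1 | 6.9 | 5.0 |
| larch | 30.0 | 3.3 | 23.6 | 60.2 | 9.0 | 2.6 |
| cedar | 4.00 | 11.9 | 1.2 | 26.9 | 2.1 | 57.7 |
| cedar | 10.0 | 12.8 | 7.6 | 40.6 | 2.8 | 33.6 |
| cedar | 20.0 | 8.4 | 15.2 | 48.2 | 4.7 | 21.0 |
| cedar | 30.0 | 5.2 | 18.3 | 51.2 | 6.6 | 17.4 |

(scatter of a reading: 0.5 percentage points)

- a reading of intermediate B is of its free form alone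

- which of these there is most of at the end, counted by the starting material in it, dawn (product / starting material / intermediate D / intermediate E / intermediate B)
- which of these there is most of at the end, counted by the starting material in it, autumn (product / starting material / intermediate D / intermediate E / intermediate B)
- the largest of these amounts at the end, in percent of the starting material charged, dawn
- the largest of these amounts at the end, in percent of the starting material charged, autumn

At the last readings, product over starting material lost was 0.603 in maple, 0.618 in larch and 0.620 in cedar, though the partner charge ran from 0.16 M to 0.36 M. Their mean, 0.614, I called the product share, a selectivity factor read from the readings: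

product = product share × starting material lost

Cedar had dawn's partner charge, but partner was being used up from the start, so I took from cedar's first reading only an average first-order rate up to 4.00 min, and used it for dawn:

average rate = 0.137 min⁻¹

Dawn's product should therefore have risen at about 0.0841 min⁻¹ of the charge over those first minutes. It should have crossed the falling starting material where both equalled

share/(share + 1) = 0.380,

at 7.06 min if the average rate held. The knee lay beyond: cedar's product gained 14 percentage points between its first two readings and 3 points between its last two.

For the level, maple's starting material lost plus intermediates D and E came to 79.1%, against a partner charge of 0.800 of the starting material. So I let the side route take a second equivalent: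

lost at the level = equivalents/(2 − share) = 0.866

level of product = 0.532

Taking starting material from cedar, 0.192 midway between its last two readings and 17.4% at the last, the share gave 0.496 for dawn and 0.507 for autumn.

The forecast named product in dawn and product in autumn, at 49.3% and 50.6%, saying of cedar “so it is the best guide”. My dawn figure stood higher.

Dawn gave 50.4% and autumn 51.5%, with product the largest in both, as the forecast said.

    coupling partner + intermediate C → intermediate D (k = 11.0 M⁻¹ min⁻¹)
    intermediate A → intermediate B (k = 2.40 min⁻¹)
    intermediate B ⇌ intermediate C (K = 0.530, k = 0.130 min⁻¹)
    starting material + coupling partner → product (k = 0.470 M⁻¹ min⁻¹)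
    intermediate D ⇌ intermediate E (K = 0.370, k = 0.660 min⁻¹)
    capture agent + intermediate D → trapped intermediate (k = 0.630 M⁻¹ min⁻¹)
    starting material + coupling partner ⇌ intermediate A (K = 83.0 M⁻¹, k = 0.290 M⁻¹ min⁻¹)

The capture step changed dawn's product by nothing, and trapped intermediate stood at 0.499%. With the starting material found, 18.6% in dawn and 16.8% in autumn, the share gives 0.500 and 0.511.

The neighbour with 0.41 M of partner had 2.05 equiv, above 2 minus the share, so starting material became the limiting reagent and the share itself, 0.614, was my level. That flask gave 60.7% of product with 1.88% of starting material left.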